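**Assumption:** the identifier is taken to mean exactly the given SMILES, i.e. the (3Z,4S,5R)-lactone with a (3R)-carbinol and 4E,8E-alkenes in the side chain. Catalyst and ligand antipodes are named for the accepted sense of induction and would be confirmed by Mosher ester analysis on first use.

## Retrosynthetic overview

1. Target ⇐ global desilylation of a bis-silylated lactone. The only ring (the γ-lactone) is closed in the penultimate step, by lactonisation of the C5 hydroxyl onto a methyl ester.
2. The C3–C4 bond, the Z-alkylidene and the C4 carbinol come from one proposed copper hydride-catalysed reductive aldol-type coupling of a 2-alkynoate with an (R)-α-silyloxy aldehyde.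
3. The ynoate comes from geraniol: terminal E-allylic oxidation, catalytic asymmetric propargylation (side-chain carbinol), silylation, alkyne carboxylation.
4. The aldehyde comes from (R)-solketal (C5 from the chiral pool): oxidation, isopropylidene Wittig, acetonide hydrolysis, bis-silylation, oxidative unmasking of the primary silyl ether.

## Route

Step 1
Reactants: 1 geraniol ((2E)-3,7-dimethylocta-2,6-dien-1-ol)
Product: 2 tert-butyl{[(2E)-3,7-dimethylocta-2,6-dien-1-yl]oxy}diphenylsilane
Conditions: TBDPSCl, imidazole, CH2Cl2, 0 °C to rt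
Reagents that add atoms: tert-butyl(chloro)diphenylsilane, CC(C)(C)[Si](Cl)(c1ccccc1)c1ccccc1
Why: Imidazole-promoted silyl ether formation at the primary allylic alcohol gives a base-stable, fluoride-labile group that survives the later organolithium step.

Step 2
Reactants: 2 tert-butyl{[(2E)-3,7-dimethylocta-2,6-dien-1-yl]oxy}diphenylsilane
Product: 3 (2E,6E)-8-[(tert-butyldiphenylsilyl)oxy]-2,6-dimethylocta-2,6-dien-1-ol
Conditions: SeO2 (0.2 equiv), t-BuOOH (70% aq., 3 equiv), salicylic acid (0.1 equiv), CH2Cl2, 0 °C to rt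
Reagents that add atoms: tert-butyl hydroperoxide, CC(C)(C)OO (terminal oxygen source); selenium dioxide, O=[Se]=O (catalytic oxygen carrier)
Why: Catalytic SeO2/t-BuOOH allylic oxidation (ene reaction followed by 2,3-sigmatropic rearrangement) reacts at the more electron-rich terminal trisubstituted alkene and selectively at its E-methyl group, giving the E-allylic alcohol.

Step 3
Reactants: 3 (2E,6E)-8-[(tert-butyldiphenylsilyl)oxy]-2,6-dimethylocta-2,6-dien-1-ol
Product: 4 (2E,6E)-8-[(tert-butyldiphenylsilyl)oxy]-2,6-dimethylocta-2,6-dienal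
Conditions: MnO2 (15 equiv), CH2Cl2, rt
Reagents that add atoms: none
Why: MnO2 is a chemoselective oxidant for allylic alcohols and gives the enal with retention of the E geometry.

Step 4
Reactants: 4 (2E,6E)-8-[(tert-butyldiphenylsilyl)oxy]-2,6-dimethylocta-2,6-dienal
Product: 6 (4R,5E,9E)-11-[(tert-butyldiphenylsilyl)oxy]-5,9-dimethylundeca-5,9-dien-1-yn-4-ol, via pinacol borate ester 5 (not isolated)
Conditions: allenylboronic acid pinacol ester (1.5 equiv), (R)-TRIP [(R)-3,3'-bis(2,4,6-triisopropylphenyl)-1,1'-binaphthyl-2,2'-diyl hydrogen phosphate] (10 mol%), 4 Å MS, toluene, −20 °C; aq. NaHCO3 work-up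
Reagents that add atoms: 4,4,5,5-tetramethyl-2-(propa-1,2-dien-1-yl)-1,3,2-dioxaborolane, C=C=CB1OC(C)(C)C(C)(C)O1
Why: Chiral phosphoric acid-catalysed allenylboration (SE2' propargylation through a closed chair transition state, the acid hydrogen-bonding to the boronate oxygen and the formyl hydrogen) delivers the propargyl group to the Re face of the enal under (R)-TRIP control, setting the carbinol as 4R, and the borate ester 5 is hydrolysed on work-up.

Step 5
Reactants: 6 (4R,5E,9E)-11-[(tert-butyldiphenylsilyl)oxy]-5,9-dimethylundeca-5,9-dien-1-yn-4-ol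
Product: 7 (4R,5E,9E)-4-[(tert-butyldimethylsilyl)oxy]-11-[(tert-butyldiphenylsilyl)oxy]-5,9-dimethylundeca-5,9-dien-1-yne
Conditions: TBSCl, imidazole, DMF, rt
Reagents that add atoms: tert-butyl(chloro)dimethylsilane, CC(C)(C)[Si](C)(C)Cl
Why: Imidazole-promoted silylation of the secondary allylic alcohol leaves the configuration untouched, and the TBS ether later blocks competing δ-lactone formation.

Step 6
Reactants: 7 (4R,5E,9E)-4-[(tert-butyldimethylsilyl)oxy]-11-[(tert-butyldiphenylsilyl)oxy]-5,9-dimethylundeca-5,9-dien-1-yne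
Product: 9 methyl (5R,6E,10E)-5-[(tert-butyldimethylsilyl)oxy]-12-[(tert-butyldiphenylsilyl)oxy]-6,10-dimethyldodeca-6,10-dien-2-ynoate, via lithium acetylide 8 (not isolated)
Conditions: n-BuLi, THF, −78 °C; then ClCO2Me, −78 to 0 °C
Reagents that add atoms: methyl chloroformate, COC(=O)Cl
Why: Deprotonation of the terminal alkyne and C-acylation of the lithium acetylide by methyl chloroformate is the standard route to 2-alkynoates, and the silyl ethers and the stereocentre are inert.

Step 7
Reactants: 10 (R)-solketal ([(4R)-2,2-dimethyl-1,3-dioxolan-4-yl]methanol)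
Product: 11 (4S)-2,2-dimethyl-1,3-dioxolane-4-carbaldehyde
Conditions: (COCl)2, DMSO, CH2Cl2, −78 °C; then Et3N, −78 to 0 °C
Reagents that add atoms: none
Why: Swern oxidation at low temperature oxidises the primary alcohol without epimerising the adjacent stereocentre (the descriptor changes from R to S only because the substituent priorities change).

Step 8
Reactants: 11 (4S)-2,2-dimethyl-1,3-dioxolane-4-carbaldehyde
Product: 12 (4R)-2,2-dimethyl-4-(2-methylprop-1-en-1-yl)-1,3-dioxolane
Conditions: isopropyltriphenylphosphonium iodide, n-BuLi, THF, 0 °C; then 11, −78 °C to rt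
Reagents that add atoms: isopropyltriphenylphosphonium iodide, CC(C)[P+](c1ccccc1)(c1ccccc1)c1ccccc1.[I-]
Why: Wittig olefination with the unstabilised isopropylidene ylide raises no alkene-geometry issue (two identical methyl groups), and the cold addition leaves the oxygenated stereocentre, the future lactone C5, intact.

Step 9
Reactants: 12 (4R)-2,2-dimethyl-4-(2-methylprop-1-en-1-yl)-1,3-dioxolane
Product: 13 (2R)-4-methylpent-3-ene-1,2-diol
Conditions: AcOH–H2O (4:1), rt
Reagents that add atoms: none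
Why: Mild aqueous acid hydrolysis of the isopropylidene acetal does not break the C–O bond at the allylic stereocentre, so the configuration is kept.

Step 10
Reactants: 13 (2R)-4-methylpent-3-ene-1,2-diol
Product: 14 (2R)-4-methyl-1,2-bis[(triethylsilyl)oxy]pent-3-ene
Conditions: TESCl (2.3 equiv), imidazole, CH2Cl2, 0 °C
Reagents that add atoms: chlorotriethylsilane, CC[Si](Cl)(CC)CC
Why: Exhaustive silylation of both hydroxyls sets up differentiation of the primary from the secondary position in the next step.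

Step 11
Reactants: 14 (2R)-4-methyl-1,2-bis[(triethylsilyl)oxy]pent-3-ene
Product: 15 (2R)-4-methyl-2-[(triethylsilyl)oxy]pent-3-enal
Conditions: (COCl)2, DMSO, CH2Cl2, −78 to −40 °C; then i-Pr2NEt, −78 to −30 °C; cold pH 7 buffer
Reagents that add atoms: none
Why: Under Swern conditions the primary triethylsilyl ether is cleaved by the chlorosulfonium salt and oxidised directly to the aldehyde while the hindered secondary triethylsilyl ether survives, and the cold hindered-base protocol avoids epimerisation or conjugation of the α-silyloxy β,γ-unsaturated aldehyde, which is used at once.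

Step 12
Reactants: 9 methyl (5R,6E,10E)-5-[(tert-butyldimethylsilyl)oxy]-12-[(tert-butyldiphenylsilyl)oxy]-6,10-dimethyldodeca-6,10-dien-2-ynoate; 15 (2R)-4-methyl-2-[(triethylsilyl)oxy]pent-3-enal
Product: 17 methyl (2Z,5R,6E,10E)-5-[(tert-butyldimethylsilyl)oxy]-12-[(tert-butyldiphenylsilyl)oxy]-2-{(1S,2R)-1-hydroxy-4-methyl-2-[(triethylsilyl)oxy]pent-3-en-1-yl}-6,10-dimethyldodeca-2,6,10-trienoate, via dimethoxy(methyl)silyl ether 16 (not isolated)
Conditions: Cu(OAc)2 (5 mol%), (R)-DTBM-SEGPHOS [(R)-5,5'-bis{bis(3,5-di-tert-butyl-4-methoxyphenyl)phosphino}-4,4'-bi-1,3-benzodioxole] (6 mol%), (MeO)2MeSiH (1.2 equiv, slow addition), toluene, −40 °C; then pH 7 buffer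
Reagents that add atoms: none
Why: Proposed new method: a ligand-bound copper hydride (monovalent copper, formed from Cu(OAc)2 and the silane) should add syn across the electron-poor triple bond of 9 (H to the β-carbon, Cu to the α-carbon) faster than it reduces the hindered aldehyde, and the resulting α-cuprio enoate/copper allenolate should attack 15 through the lobe cis to the new β-hydrogen so that ester and CH2 chain end up cis (2Z), while the aldehyde is attacked anti to its C–OSiEt3 bond (Felkin–Anh, reinforced by the matched bisphosphine, the antipode being fixed in a two-run screen) to give the 1S,2R anti-relationship; silyl transfer from the silane to the copper aldolate turns the catalyst over and slow silane addition limits 1,2-reduction of 15 and over-reduction of the product; the closest known reaction types are copper hydride-catalysed reductive aldol couplings of acrylates and allenoates with carbonyl compounds and the stoichiometric hydroalumination of alkynoates followed by aldehyde addition.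

Step 13
Reactants: 17 methyl (2Z,5R,6E,10E)-5-[(tert-butyldimethylsilyl)oxy]-12-[(tert-butyldiphenylsilyl)oxy]-2-{(1S,2R)-1-hydroxy-4-methyl-2-[(triethylsilyl)oxy]pent-3-en-1-yl}-6,10-dimethyldodeca-2,6,10-trienoate
Product: 19 (3Z,4S,5R)-3-{(3R,4E,8E)-3-[(tert-butyldimethylsilyl)oxy]-10-[(tert-butyldiphenylsilyl)oxy]-4,8-dimethyldeca-4,8-dien-1-ylidene}-4-hydroxy-5-(2-methylprop-1-en-1-yl)oxolan-2-one, via diol ester 18 (not isolated)
Conditions: pyridinium p-toluenesulfonate (0.2 equiv), MeOH–CH2Cl2, 0 °C to rt; then toluene, 40 °C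
Reagents that add atoms: none
Why: Acid-catalysed methanolysis removes only the most labile (triethylsilyl) ether and the freed C5 hydroxyl closes the five-membered lactone by transesterification onto the methyl ester (the only lactone possible because the side-chain hydroxyl is still silylated), with no stereocentre or alkene geometry touched.

Step 14
Reactants: 19 (3Z,4S,5R)-3-{(3R,4E,8E)-3-[(tert-butyldimethylsilyl)oxy]-10-[(tert-butyldiphenylsilyl)oxy]-4,8-dimethyldeca-4,8-dien-1-ylidene}-4-hydroxy-5-(2-methylprop-1-en-1-yl)oxolan-2-one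
Product: 20 (3Z,4S,5R)-3-[(3R,4E,8E)-3,10-dihydroxy-4,8-dimethyldeca-4,8-dien-1-ylidene]-4-hydroxy-5-(2-methylprop-1-en-1-yl)oxolan-2-one (CNP0209732.3)
Conditions: HF·pyridine, pyridine, THF, 0 °C to rt
Reagents that add atoms: none
Why: Buffered HF·pyridine cleaves the remaining secondary TBS and primary TBDPS ethers (fluoride-driven desilylation) under weakly acidic conditions that avoid retro-aldol, alkene isomerisation or translactonisation of the base-sensitive hydroxy lactone.

## Compound list

1 | geraniol, (2E)-3,7-dimethylocta-2,6-dien-1-ol | CC(C)=CCC/C(C)=C/CO | starting material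
2 | tert-butyl{[(2E)-3,7-dimethylocta-2,6-dien-1-yl]oxy}diphenylsilane | CC(C)=CCC/C(C)=C/CO[Si](c1ccccc1)(c1ccccc1)C(C)(C)C | intermediate
3 | (2E,6E)-8-[(tert-butyldiphenylsilyl)oxy]-2,6-dimethylocta-2,6-dien-1-ol | OC/C(C)=C/CC/C(C)=C/CO[Si](c1ccccc1)(c1ccccc1)C(C)(C)C | intermediate
4 | (2E,6E)-8-[(tert-butyldiphenylsilyl)oxy]-2,6-dimethylocta-2,6-dienal | O=C/C(C)=C/CC/C(C)=C/CO[Si](c1ccccc1)(c1ccccc1)C(C)(C)C | intermediate
5 | 2-{[(4R,5E,9E)-11-[(tert-butyldiphenylsilyl)oxy]-5,9-dimethylundeca-5,9-dien-1-yn-4-yl]oxy}-4,4,5,5-tetramethyl-1,3,2-dioxaborolane (pinacol borate ester of 6) | C#CC[C@@H](OB1OC(C)(C)C(C)(C)O1)/C(C)=C/CC/C(C)=C/CO[Si](c1ccccc1)(c1ccccc1)C(C)(C)C | intermediate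
6 | (4R,5E,9E)-11-[(tert-butyldiphenylsilyl)oxy]-5,9-dimethylundeca-5,9-dien-1-yn-4-ol | C#CC[C@@H](O)/C(C)=C/CC/C(C)=C/CO[Si](c1ccccc1)(c1ccccc1)C(C)(C)C | intermediate
7 | (4R,5E,9E)-4-[(tert-butyldimethylsilyl)oxy]-11-[(tert-butyldiphenylsilyl)oxy]-5,9-dimethylundeca-5,9-dien-1-yne | C#CC[C@@H](O[Si](C)(C)C(C)(C)C)/C(C)=C/CC/C(C)=C/CO[Si](c1ccccc1)(c1ccccc1)C(C)(C)C | intermediate
8 | [(4R,5E,9E)-4-[(tert-butyldimethylsilyl)oxy]-11-[(tert-butyldiphenylsilyl)oxy]-5,9-dimethylundeca-5,9-dien-1-yn-1-yl]lithium (lithium acetylide of 7) | [Li]C#CC[C@@H](O[Si](C)(C)C(C)(C)C)/C(C)=C/CC/C(C)=C/CO[Si](c1ccccc1)(c1ccccc1)C(C)(C)C | intermediate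
9 | methyl (5R,6E,10E)-5-[(tert-butyldimethylsilyl)oxy]-12-[(tert-butyldiphenylsilyl)oxy]-6,10-dimethyldodeca-6,10-dien-2-ynoate | COC(=O)C#CC[C@@H](O[Si](C)(C)C(C)(C)C)/C(C)=C/CC/C(C)=C/CO[Si](c1ccccc1)(c1ccccc1)C(C)(C)C | intermediate
10 | (R)-solketal, [(4R)-2,2-dimethyl-1,3-dioxolan-4-yl]methanol | CC1(C)OC[C@@H](CO)O1 | starting material
11 | (4S)-2,2-dimethyl-1,3-dioxolane-4-carbaldehyde | CC1(C)OC[C@@H](C=O)O1 | intermediate
12 | (4R)-2,2-dimethyl-4-(2-methylprop-1-en-1-yl)-1,3-dioxolane | CC1(C)OC[C@@H](C=C(C)C)O1 | intermediate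
13 | (2R)-4-methylpent-3-ene-1,2-diol | CC(C)=C[C@@H](O)CO | intermediate
14 | (2R)-4-methyl-1,2-bis[(triethylsilyl)oxy]pent-3-ene | CC(C)=C[C@@H](O[Si](CC)(CC)CC)CO[Si](CC)(CC)CC | intermediate
15 | (2R)-4-methyl-2-[(triethylsilyl)oxy]pent-3-enal | CC(C)=C[C@@H](O[Si](CC)(CC)CC)C=O | intermediate
16 | methyl (2Z,5R,6E,10E)-5-[(tert-butyldimethylsilyl)oxy]-12-[(tert-butyldiphenylsilyl)oxy]-2-{(1S,2R)-1-{[dimethoxy(methyl)silyl]oxy}-4-methyl-2-[(triethylsilyl)oxy]pent-3-en-1-yl}-6,10-dimethyldodeca-2,6,10-trienoate (silyl ether of 17) | COC(=O)/C(=C\C[C@@H](O[Si](C)(C)C(C)(C)C)/C(C)=C/CC/C(C)=C/CO[Si](c1ccccc1)(c1ccccc1)C(C)(C)C)[C@H](O[Si](C)(OC)OC)[C@@H](C=C(C)C)O[Si](CC)(CC)CC | intermediate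
17 | methyl (2Z,5R,6E,10E)-5-[(tert-butyldimethylsilyl)oxy]-12-[(tert-butyldiphenylsilyl)oxy]-2-{(1S,2R)-1-hydroxy-4-methyl-2-[(triethylsilyl)oxy]pent-3-en-1-yl}-6,10-dimethyldodeca-2,6,10-trienoate | COC(=O)/C(=C\C[C@@H](O[Si](C)(C)C(C)(C)C)/C(C)=C/CC/C(C)=C/CO[Si](c1ccccc1)(c1ccccc1)C(C)(C)C)[C@H](O)[C@@H](C=C(C)C)O[Si](CC)(CC)CC | intermediate
18 | methyl (2Z,5R,6E,10E)-5-[(tert-butyldimethylsilyl)oxy]-12-[(tert-butyldiphenylsilyl)oxy]-2-[(1S,2R)-1,2-dihydroxy-4-methylpent-3-en-1-yl]-6,10-dimethyldodeca-2,6,10-trienoate (diol ester) | COC(=O)/C(=C\C[C@@H](O[Si](C)(C)C(C)(C)C)/C(C)=C/CC/C(C)=C/CO[Si](c1ccccc1)(c1ccccc1)C(C)(C)C)[C@H](O)[C@@H](C=C(C)C)O | intermediate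
19 | (3Z,4S,5R)-3-{(3R,4E,8E)-3-[(tert-butyldimethylsilyl)oxy]-10-[(tert-butyldiphenylsilyl)oxy]-4,8-dimethyldeca-4,8-dien-1-ylidene}-4-hydroxy-5-(2-methylprop-1-en-1-yl)oxolan-2-one | CC(C)=C[C@H]1OC(=O)/C(=C\C[C@@H](O[Si](C)(C)C(C)(C)C)/C(C)=C/CC/C(C)=C/CO[Si](c2ccccc2)(c2ccccc2)C(C)(C)C)[C@@H]1O | intermediate
20 | (3Z,4S,5R)-3-[(3R,4E,8E)-3,10-dihydroxy-4,8-dimethyldeca-4,8-dien-1-ylidene]-4-hydroxy-5-(2-methylprop-1-en-1-yl)oxolan-2-one (CNP0209732.3) | CC(C)=C[C@H]1OC(=O)/C(=C\C[C@@H](O)/C(C)=C/CC/C(C)=C/CO)[C@@H]1O | target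

## Step count and risk

Total step count: 14. Longest linear sequence: 9 steps (steps 1 to 6, then 12 to 14).

The three steps most likely to fail:

**Step 12 (the proposed copper hydride coupling).** Risks are competing 1,2-reduction of 15, over-reduction of the enoate product and a low anti:syn ratio. The fallback is known chemistry; it sets out from 9 and comes back to the route at 17. Ynoate 9 is hydroaluminated with i-Bu2AlH/N-methylmorpholine N-oxide in THF at 0 °C (syn 1,4-hydroalumination of alkynoates). This gives the alkenylalane methyl (2E,5R,6E,10E)-2-[bis(2-methylpropyl)alumanyl]-5-[(tert-butyldimethylsilyl)oxy]-12-[(tert-butyldiphenylsilyl)oxy]-6,10-dimethyldodeca-2,6,10-trienoate F1. F1 is treated with 15 at −78 °C. Substitution at the alkenyl–Al carbon with retention gives the same Z-alkylidene, and Felkin–Anh addition favours the anti carbinol. Work-up with aqueous potassium sodium tartrate gives 17, and the minor syn diastereomer is removed on silica.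

**Step 11 (direct oxidation of the bis-silyl ether to the epimerisable aldehyde).** Risks are incomplete primary desilylation, loss of the secondary silyl ether and partial racemisation by the amine base. The fallback sets out from 14 and comes back at 15, going through the free alcohol and a base-free oxidant instead. HF·pyridine/pyridine in THF at −10 °C cleaves only the primary silyl ether to give (2R)-4-methyl-2-[(triethylsilyl)oxy]pent-3-en-1-ol F2. F2 is oxidised with Dess–Martin periodinane/NaHCO3 in CH2Cl2 at 0 °C, and 15 is passed through a short cold pad of deactivated silica and used immediately.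

**Step 4 (catalytic asymmetric propargylation of an α-branched enal).** Risks are slow turnover and insufficient enantioselectivity.

## Further compounds

F1 | step 12 | methyl (2E,5R,6E,10E)-2-[bis(2-methylpropyl)alumanyl]-5-[(tert-butyldimethylsilyl)oxy]-12-[(tert-butyldiphenylsilyl)oxy]-6,10-dimethyldodeca-2,6,10-trienoate | COC(=O)/C(=C\C[C@@H](O[Si](C)(C)C(C)(C)C)/C(C)=C/CC/C(C)=C/CO[Si](c1ccccc1)(c1ccccc1)C(C)(C)C)[Al](CC(C)C)CC(C)C
F2 | step 11 | (2R)-4-methyl-2-[(triethylsilyl)oxy]pent-3-en-1-ol | CC(C)=C[C@@H](O[Si](CC)(CC)CC)CO
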